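**Retrosynthetic overview**

1. Target 22 ⇐ 21 ⇐ 20 ⇐ 18 by late debenzylation, desilylation and acylation of O3; the pyran C ring of 18 is closed last through O1–C2 (Mitsunobu, inversion at C2) from anti diol 17.
2. Feature used: on the A ring the carbon substituent at C4a sits between the oxygenated carbons C5 and C8a, with the third oxygen at C7 para to it. This 2-alkylphloroglucinol pattern maps onto a siloxyalkyne (C4a, C5) plus an alkoxyvinylketene (C6, C7, C8, C8a).
3. A ring of 16 ⇐ siloxyalkyne 9 + 3-(benzyloxy)cyclobutenone 11: benzannulation forming C4a–C8a, C5–C6 and C8–C8a and leaving the C8a phenol free.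
4. 9 ⇐ terminal alkyne 6 (acetylide oxidation, O-silylation) ⇐ erythro epoxy alcohol 3 + acetylide ⇐ kinetic resolution of vinyl carbinol 2 ⇐ aldehyde 1 + vinyl Grignard.
5. Ring order: the B ring and the galloyl ring are bought, the A ring is built in step 8, the C ring is closed in step 10.

Key step: step 8

Assumption: aldehyde 1, cyclobutenone 10 and acid 19 are taken as commercial, and the B-ring benzylic C–O bond is taken to be configurationally stable to weak acids (PPTS, acetic acid) at or below 45 °C.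

**Route**

Step 1
Reactants: 1 3-(benzyloxy)-4-methoxybenzaldehyde
Product: 2 rac-1-[3-(benzyloxy)-4-methoxyphenyl]prop-2-en-1-ol
Conditions: CH2=CHMgBr, THF, 0 °C; aq. NH4Cl
Reagents that add atoms: vinylmagnesium bromide, C=C[Mg]Br
Why: Grignard 1,2-addition to the aryl aldehyde should give the secondary allylic alcohol, deliberately racemic because the carbinol centre is resolved in step 2.

Step 2
Reactants: 2 rac-1-[3-(benzyloxy)-4-methoxyphenyl]prop-2-en-1-ol
Product: 3 (S)-[3-(benzyloxy)-4-methoxyphenyl][(2R)-oxiran-2-yl]methanol (erythro)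
Conditions: Ti(OiPr)4 (0.15 equiv), L-(+)-DIPT (0.18 equiv), t-BuOOH (0.45 equiv), 4 Å MS, CH2Cl2, −20 °C
Reagents that add atoms: tert-butyl hydroperoxide, CC(C)(C)OO
Why: Sharpless kinetic resolution of a secondary allylic alcohol: with L-(+)-DIPT the (R)-alcohol should be epoxidised much faster and on the alkene face that gives the erythro (1S,2R) epoxy alcohol, so the tartrate sets the oxirane CH (later C3, R) and selects the carbinol configuration (later C2), leaving the (S)-alcohol unreacted.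

Step 3
Reactants: 3 (S)-[3-(benzyloxy)-4-methoxyphenyl][(2R)-oxiran-2-yl]methanol
Product: 4 (2R)-2-{(S)-[3-(benzyloxy)-4-methoxyphenyl][(2-methoxypropan-2-yl)oxy]methyl}oxirane
Conditions: 2-methoxypropene, PPTS (cat.), CH2Cl2, 0 °C; Et3N quench
Reagents that add atoms: 2-methoxypropene, COC(C)=C
Why: Acid-catalysed addition of the alcohol to the enol ether (mixed-ketal protection) masks the carbinol without touching a stereocentre and blocks Payne rearrangement under the basic conditions of step 4.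

Step 4
Reactants: 4 (2R)-2-{(S)-[3-(benzyloxy)-4-methoxyphenyl][(2-methoxypropan-2-yl)oxy]methyl}oxirane
Product: 5 (1S,2R)-1-[3-(benzyloxy)-4-methoxyphenyl]-1-[(2-methoxypropan-2-yl)oxy]pent-4-yn-2-ol
Conditions: LiC≡CH·H2NCH2CH2NH2, DMSO, rt; H2O
Reagents that add atoms: lithium acetylide–ethylenediamine complex, [Li]C#C.NCCN
Why: SN2 opening of the monosubstituted epoxide at its CH2 terminus by the acetylide forms the C4–C(alkyne) bond, breaks no bond at either stereocentre and leaves the base-stable ketal intact.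

Step 5
Reactants: 5 (1S,2R)-1-[3-(benzyloxy)-4-methoxyphenyl]-1-[(2-methoxypropan-2-yl)oxy]pent-4-yn-2-ol
Product: 6 (4R,5S)-5-[3-(benzyloxy)-4-methoxyphenyl]-2,2-dimethyl-4-(prop-2-yn-1-yl)-1,3-dioxolane (cis-acetonide of the anti diol)
Conditions: PPTS (cat.), 4 Å MS, CH2Cl2, rt
Reagents that add atoms: none
Why: Acid-catalysed intramolecular transketalisation: the mixed ketal ionises at the isopropylidene carbon and the neighbouring hydroxyl captures the oxocarbenium ion, closing the cis-dioxolane with loss of methanol and no change at either stereocentre.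

Step 6
Reactants: 6 (4R,5S)-5-[3-(benzyloxy)-4-methoxyphenyl]-2,2-dimethyl-4-(prop-2-yn-1-yl)-1,3-dioxolane
Product: 9 triisopropyl({3-[(4R,5S)-5-[3-(benzyloxy)-4-methoxyphenyl]-2,2-dimethyl-1,3-dioxolan-4-yl]prop-1-yn-1-yl}oxy)silane, via lithium acetylide 7 (not isolated), via lithium ynolate 8 (not isolated)
Conditions: LiHMDS, THF, −78 °C; LiOOt-Bu (from t-BuOOH + LiHMDS), −78 → 0 °C; TIPSOTf, −78 → 0 °C; chromatography on Et3N-deactivated silica
Reagents that add atoms: lithium tert-butyl peroxide (made from tert-butyl hydroperoxide), [Li]OOC(C)(C)C; triisopropylsilyl trifluoromethanesulfonate, CC(C)[Si](OS(=O)(=O)C(F)(F)F)(C(C)C)C(C)C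
Why: Oxidation of a lithium acetylide by lithium tert-butyl peroxide (electrophilic oxygen transfer to the acetylide carbon) should give the lithium ynolate, which the bulky silyl triflate silylates on oxygen to the siloxyalkyne, while the acetonide and the ethers are inert to these bases.

Step 7
Reactants: 10 3-ethoxycyclobut-2-en-1-one
Product: 11 3-(benzyloxy)cyclobut-2-en-1-one
Conditions: BnOH (3 equiv), TsOH·H2O (5 mol%), toluene, 40 °C, reduced pressure (−EtOH)
Reagents that add atoms: benzyl alcohol, OCc1ccccc1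
Why: Acid-catalysed vinylogous transesterification (addition–elimination at C3 of the β-alkoxy enone through the mixed ketal, as in alkoxy exchange of squarate esters) should be driven to the benzyl enol ether by removal of ethanol.

Step 8
Reactants: 9 triisopropyl({3-[(4R,5S)-5-[3-(benzyloxy)-4-methoxyphenyl]-2,2-dimethyl-1,3-dioxolan-4-yl]prop-1-yn-1-yl}oxy)silane; 11 3-(benzyloxy)cyclobut-2-en-1-one
Product: 16 5-(benzyloxy)-2-{[(4R,5S)-5-[3-(benzyloxy)-4-methoxyphenyl]-2,2-dimethyl-1,3-dioxolan-4-yl]methyl}-3-[(triisopropylsilyl)oxy]phenol, via vinylketene 12 (not isolated), via vinylcyclobutenone 13 (not isolated), via dienylketene 14 (not isolated), via cyclohexadienone 15 (not isolated)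
Conditions: 9 (1.0 equiv), 11 (1.3 equiv), toluene, 80 °C then 110 °C, Ar, sealed tube
Reagents that add atoms: none
Why: Danheiser benzannulation: thermal 4π electrocyclic opening of 11 gives vinylketene 12, whose ketene C=C adds to the siloxyalkyne in a [2+2] cycloaddition to give 13; 4π opening of 13 to dienylketene 14, 6π electrocyclisation to 15 and tautomerisation should give phenol 16. The closest known reaction type is the cyclobutenone–siloxyalkyne aromatic annulation to resorcinol monosilyl ethers, here run with a 3-alkoxy (vinylogous ester) cyclobutenone, which is why the higher final temperature is planned for ring opening. The transient four-membered ring closes by the ketene–alkyne [2+2] cycloaddition (forming C4a–C8a and C5–C6), and the benzene A ring closes by thermal disrotatory 6π electrocyclisation (forming C8–C8a), with release of strain from two successive cyclobutenones driving the cascade. No stereocentre is created in the product, because the sp3 ring carbon of 13 is lost on ring opening, and the two dioxolane centres are remote from the reacting π systems under neutral thermal conditions. The selectivity needed is the regiochemistry of the ketene–alkyne union: the oxygen lone pair polarises the ynol ether so that the carbon bearing the CH2 chain is nucleophilic and bonds to the electrophilic ketene carbonyl carbon. This places the side chain (C4a) between the free phenol (C8a) and the silyloxy carbon (C5), with the benzyloxy group para (C7).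

Step 9
Reactants: 16 5-(benzyloxy)-2-{[(4R,5S)-5-[3-(benzyloxy)-4-methoxyphenyl]-2,2-dimethyl-1,3-dioxolan-4-yl]methyl}-3-[(triisopropylsilyl)oxy]phenol
Product: 17 (1S,2R)-1-[3-(benzyloxy)-4-methoxyphenyl]-3-{4-(benzyloxy)-2-hydroxy-6-[(triisopropylsilyl)oxy]phenyl}propane-1,2-diol
Conditions: AcOH/H2O/THF (3:1:1), 45 °C
Reagents that add atoms: none
Why: Acid-catalysed acetal hydrolysis of the cis-dioxolane proceeds through the isopropylidene oxocarbenium ion, so neither C–O bond at the stereocentres is broken, and the aryl silyl ether and the benzyl ethers are stable to aqueous acetic acid.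

Step 10
Reactants: 17 (1S,2R)-1-[3-(benzyloxy)-4-methoxyphenyl]-3-{4-(benzyloxy)-2-hydroxy-6-[(triisopropylsilyl)oxy]phenyl}propane-1,2-diol
Product: 18 (2R,3R)-7-(benzyloxy)-2-[3-(benzyloxy)-4-methoxyphenyl]-5-[(triisopropylsilyl)oxy]-3,4-dihydro-2H-chromen-3-ol
Conditions: PPh3, DIAD, toluene (high dilution), 0 °C → rt
Reagents that add atoms: none
Why: Intramolecular Mitsunobu etherification (6-exo-tet): the phenol, the only acidic hydroxyl, should displace the oxyphosphonium of the benzylic hydroxyl with inversion, converting (S)-C2 of the anti diol into (2R) and so giving the 2,3-cis (2R,3R) flavan-3-ol with C3 untouched.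

Step 11
Reactants: 18 (2R,3R)-7-(benzyloxy)-2-[3-(benzyloxy)-4-methoxyphenyl]-5-[(triisopropylsilyl)oxy]-3,4-dihydro-2H-chromen-3-ol; 19 3,4,5-tris(benzyloxy)benzoic acid
Product: 20 (2R,3R)-7-(benzyloxy)-2-[3-(benzyloxy)-4-methoxyphenyl]-5-[(triisopropylsilyl)oxy]-3,4-dihydro-2H-chromen-3-yl 3,4,5-tris(benzyloxy)benzoate
Conditions: EDC·HCl, DMAP, CH2Cl2, rt
Reagents that add atoms: none
Why: Steglich esterification (carbodiimide activation, DMAP acyl transfer) acylates the only free hydroxyl, the C3 alcohol, with retention because the C3–O bond is not broken.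

Step 12
Reactants: 20 (2R,3R)-7-(benzyloxy)-2-[3-(benzyloxy)-4-methoxyphenyl]-5-[(triisopropylsilyl)oxy]-3,4-dihydro-2H-chromen-3-yl 3,4,5-tris(benzyloxy)benzoate
Product: 21 (2R,3R)-7-(benzyloxy)-2-[3-(benzyloxy)-4-methoxyphenyl]-5-hydroxy-3,4-dihydro-2H-chromen-3-yl 3,4,5-tris(benzyloxy)benzoate
Conditions: TBAF, AcOH, THF, 0 °C
Reagents that add atoms: none
Why: Fluoride-mediated cleavage of the aryl silyl ether is driven by the Si–F bond, and the acetic acid buffer keeps the medium non-basic so that the gallate ester should neither migrate nor be cleaved.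

Step 13
Reactants: 21 (2R,3R)-7-(benzyloxy)-2-[3-(benzyloxy)-4-methoxyphenyl]-5-hydroxy-3,4-dihydro-2H-chromen-3-yl 3,4,5-tris(benzyloxy)benzoate
Product: 22 4'-O-methylepicatechin-3-O-gallate
Conditions: H2 (1 atm), 20% Pd(OH)2/C, THF/MeOH, rt
Reagents that add atoms: none
Why: Catalytic hydrogenolysis of the five aryl benzyl ethers over Pearlman's catalyst should free all phenols under neutral conditions that leave the ester, the aryl methyl ether and the chroman C2–O bond intact.

**Compound list**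

1 | 3-(benzyloxy)-4-methoxybenzaldehyde | COc1ccc(C=O)cc1OCc1ccccc1 | starting material
2 | rac-1-[3-(benzyloxy)-4-methoxyphenyl]prop-2-en-1-ol | C=CC(O)c1ccc(OC)c(OCc2ccccc2)c1 | intermediate
3 | (S)-[3-(benzyloxy)-4-methoxyphenyl][(2R)-oxiran-2-yl]methanol | C1O[C@H]1[C@@H](O)c1ccc(OC)c(OCc2ccccc2)c1 | intermediate
4 | (2R)-2-{(S)-[3-(benzyloxy)-4-methoxyphenyl][(2-methoxypropan-2-yl)oxy]methyl}oxirane | C1O[C@H]1[C@@H](OC(C)(C)OC)c1ccc(OC)c(OCc2ccccc2)c1 | intermediate
5 | (1S,2R)-1-[3-(benzyloxy)-4-methoxyphenyl]-1-[(2-methoxypropan-2-yl)oxy]pent-4-yn-2-ol | C#CC[C@@H](O)[C@@H](OC(C)(C)OC)c1ccc(OC)c(OCc2ccccc2)c1 | intermediate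
6 | (4R,5S)-5-[3-(benzyloxy)-4-methoxyphenyl]-2,2-dimethyl-4-(prop-2-yn-1-yl)-1,3-dioxolane | C#CC[C@H]1OC(C)(C)O[C@H]1c1ccc(OC)c(OCc2ccccc2)c1 | intermediate
7 | lithium acetylide of 6 | [Li]C#CC[C@H]1OC(C)(C)O[C@H]1c1ccc(OC)c(OCc2ccccc2)c1 | intermediate
8 | lithium ynolate derived from 7 | [Li]OC#CC[C@H]1OC(C)(C)O[C@H]1c1ccc(OC)c(OCc2ccccc2)c1 | intermediate
9 | triisopropyl({3-[(4R,5S)-5-[3-(benzyloxy)-4-methoxyphenyl]-2,2-dimethyl-1,3-dioxolan-4-yl]prop-1-yn-1-yl}oxy)silane | CC(C)[Si](C(C)C)(C(C)C)OC#CC[C@H]1OC(C)(C)O[C@H]1c1ccc(OC)c(OCc2ccccc2)c1 | intermediate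
10 | 3-ethoxycyclobut-2-en-1-one | CCOC1=CC(=O)C1 | starting material
11 | 3-(benzyloxy)cyclobut-2-en-1-one | O=C1C=C(OCc2ccccc2)C1 | intermediate
12 | 3-(benzyloxy)buta-1,3-dien-1-one (vinylketene) | O=C=CC(=C)OCc1ccccc1 | intermediate
13 | 4-[1-(benzyloxy)ethenyl]-2-{[(4R,5S)-5-[3-(benzyloxy)-4-methoxyphenyl]-2,2-dimethyl-1,3-dioxolan-4-yl]methyl}-3-[(triisopropylsilyl)oxy]cyclobut-2-en-1-one (both C4 epimers) | O=C1C(C[C@H]2OC(C)(C)O[C@H]2c2ccc(OC)c(OCc3ccccc3)c2)=C(O[Si](C(C)C)(C(C)C)C(C)C)C1C(=C)OCc1ccccc1 | intermediate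
14 | 5-(benzyloxy)-2-{[(4R,5S)-5-[3-(benzyloxy)-4-methoxyphenyl]-2,2-dimethyl-1,3-dioxolan-4-yl]methyl}-3-[(triisopropylsilyl)oxy]hexa-1,3,5-trien-1-one (ketene and alkoxyvinyl groups cis) | O=C=C(C[C@H]1OC(C)(C)O[C@H]1c1ccc(OC)c(OCc2ccccc2)c1)/C(O[Si](C(C)C)(C(C)C)C(C)C)=C\C(=C)OCc1ccccc1 | intermediate
15 | 5-(benzyloxy)-2-{[(4R,5S)-5-[3-(benzyloxy)-4-methoxyphenyl]-2,2-dimethyl-1,3-dioxolan-4-yl]methyl}-3-[(triisopropylsilyl)oxy]cyclohexa-2,4-dien-1-one | O=C1CC(OCc2ccccc2)=CC(O[Si](C(C)C)(C(C)C)C(C)C)=C1C[C@H]1OC(C)(C)O[C@H]1c1ccc(OC)c(OCc2ccccc2)c1 | intermediate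
16 | 5-(benzyloxy)-2-{[(4R,5S)-5-[3-(benzyloxy)-4-methoxyphenyl]-2,2-dimethyl-1,3-dioxolan-4-yl]methyl}-3-[(triisopropylsilyl)oxy]phenol | Oc1cc(OCc2ccccc2)cc(O[Si](C(C)C)(C(C)C)C(C)C)c1C[C@H]1OC(C)(C)O[C@H]1c1ccc(OC)c(OCc2ccccc2)c1 | intermediate
17 | (1S,2R)-1-[3-(benzyloxy)-4-methoxyphenyl]-3-{4-(benzyloxy)-2-hydroxy-6-[(triisopropylsilyl)oxy]phenyl}propane-1,2-diol | Oc1cc(OCc2ccccc2)cc(O[Si](C(C)C)(C(C)C)C(C)C)c1C[C@@H](O)[C@@H](O)c1ccc(OC)c(OCc2ccccc2)c1 | intermediate
18 | (2R,3R)-7-(benzyloxy)-2-[3-(benzyloxy)-4-methoxyphenyl]-5-[(triisopropylsilyl)oxy]-3,4-dihydro-2H-chromen-3-ol | COc1ccc([C@H]2Oc3cc(OCc4ccccc4)cc(O[Si](C(C)C)(C(C)C)C(C)C)c3C[C@H]2O)cc1OCc1ccccc1 | intermediate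
19 | 3,4,5-tris(benzyloxy)benzoic acid | OC(=O)c1cc(OCc2ccccc2)c(OCc2ccccc2)c(OCc2ccccc2)c1 | starting material
20 | (2R,3R)-7-(benzyloxy)-2-[3-(benzyloxy)-4-methoxyphenyl]-5-[(triisopropylsilyl)oxy]-3,4-dihydro-2H-chromen-3-yl 3,4,5-tris(benzyloxy)benzoate | COc1ccc([C@H]2Oc3cc(OCc4ccccc4)cc(O[Si](C(C)C)(C(C)C)C(C)C)c3C[C@H]2OC(=O)c2cc(OCc3ccccc3)c(OCc3ccccc3)c(OCc3ccccc3)c2)cc1OCc1ccccc1 | intermediate
21 | (2R,3R)-7-(benzyloxy)-2-[3-(benzyloxy)-4-methoxyphenyl]-5-hydroxy-3,4-dihydro-2H-chromen-3-yl 3,4,5-tris(benzyloxy)benzoate | COc1ccc([C@H]2Oc3cc(OCc4ccccc4)cc(O)c3C[C@H]2OC(=O)c2cc(OCc3ccccc3)c(OCc3ccccc3)c(OCc3ccccc3)c2)cc1OCc1ccccc1 | intermediate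
22 | 4'-O-methylepicatechin-3-O-gallate | COc1ccc([C@H]2Oc3cc(O)cc(O)c3C[C@H]2OC(=O)c2cc(O)c(O)c(O)c2)cc1O | target

**Step count**

Total: 13 steps. Longest linear sequence: 12 steps (steps 1–6 and 8–13); step 7 is a one-step side branch.

**Steps most likely to fail**

1. Step 8 (benzannulation). The vinylogous-ester cyclobutenone may open too slowly at temperatures the siloxyalkyne tolerates, the alkoxyvinylketene may dimerise or polymerise faster than it is trapped, or the new phenol may be acylated by further vinylketene. Fallback: buy the A ring instead of building it, setting out from epoxy alcohol 3 and rejoining at target 22. Intermolecular Mitsunobu etherification of 3 with 3,5-bis(benzyloxy)-2-iodophenol F1 (from commercial 3,5-bis(benzyloxy)phenol and N-iodosuccinimide) would invert the benzylic carbon and give (2R)-2-{(R)-[3,5-bis(benzyloxy)-2-iodophenoxy][3-(benzyloxy)-4-methoxyphenyl]methyl}oxirane F2. Iodine–lithium exchange (n-BuLi, THF, −78 °C, then warming) and attack of the aryllithium on the oxirane CH2 would close the pyran ring to (2R,3R)-5,7-bis(benzyloxy)-2-[3-(benzyloxy)-4-methoxyphenyl]-3,4-dihydro-2H-chromen-3-ol F3. Esterification with 19 under the conditions of step 11 would give the penta-O-benzyl gallate F4, and hydrogenolysis under the conditions of step 13 would give 22.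

2. Step 10 (Mitsunobu ring closure). Stereospecificity may be lost by ionisation of the p-alkoxybenzylic oxyphosphonium, or by epoxide formation from the neighbouring C3 hydroxyl followed by phenol opening (net retention, 2,3-trans product); 5-exo closure at C3 may also compete. Fallback: two-stage activation and displacement, setting out from triol 17 and rejoining at 18. The diol would be tied up as the cyclic sulfite (4R,5S)-4-{[4-(benzyloxy)-2-hydroxy-6-[(triisopropylsilyl)oxy]phenyl]methyl}-5-[3-(benzyloxy)-4-methoxyphenyl]-1,3,2-dioxathiolane 2-oxide F5 (SOCl2, Et3N, CH2Cl2, −40 °C). This removes the free C3 alkoxide and gives a poorer, less ionisable leaving group. Phenoxide formation (Cs2CO3, DMF, 50 °C) should then open the sulfite at the benzylic carbon with inversion, and the sulfite half-ester would lose sulfur dioxide on mildly acidic aqueous work-up to give 18.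

3. Step 7 (alkoxy exchange on the cyclobutenone). Benzyl alcohol may attack the strained ring carbonyl and cleave the four-membered ring to open-chain β-alkoxycrotonate or acetoacetate esters instead of exchanging the alkoxy group. Fallback: separate the two events, setting out from 10 and rejoining at 11. Hydrolysis of 10 (cold dilute HCl) would give cyclobutane-1,3-dione F6, whose acidic enol would then be O-benzylated under neutral Mitsunobu conditions (BnOH, PPh3, DIAD, THF, 0 °C) to give 11.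

**Further compounds**

F1 | step 8 | 3,5-bis(benzyloxy)-2-iodophenol | Oc1cc(OCc2ccccc2)cc(OCc2ccccc2)c1I
F2 | step 8 | (2R)-2-{(R)-[3,5-bis(benzyloxy)-2-iodophenoxy][3-(benzyloxy)-4-methoxyphenyl]methyl}oxirane | C1O[C@H]1[C@H](Oc1cc(OCc2ccccc2)cc(OCc2ccccc2)c1I)c1ccc(OC)c(OCc2ccccc2)c1
F3 | step 8 | (2R,3R)-5,7-bis(benzyloxy)-2-[3-(benzyloxy)-4-methoxyphenyl]-3,4-dihydro-2H-chromen-3-ol | COc1ccc([C@H]2Oc3cc(OCc4ccccc4)cc(OCc4ccccc4)c3C[C@H]2O)cc1OCc1ccccc1
F4 | step 8 | (2R,3R)-5,7-bis(benzyloxy)-2-[3-(benzyloxy)-4-methoxyphenyl]-3,4-dihydro-2H-chromen-3-yl 3,4,5-tris(benzyloxy)benzoate | COc1ccc([C@H]2Oc3cc(OCc4ccccc4)cc(OCc4ccccc4)c3C[C@H]2OC(=O)c2cc(OCc3ccccc3)c(OCc3ccccc3)c(OCc3ccccc3)c2)cc1OCc1ccccc1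
F5 | step 10 | (4R,5S)-4-{[4-(benzyloxy)-2-hydroxy-6-[(triisopropylsilyl)oxy]phenyl]methyl}-5-[3-(benzyloxy)-4-methoxyphenyl]-1,3,2-dioxathiolane 2-oxide | Oc1cc(OCc2ccccc2)cc(O[Si](C(C)C)(C(C)C)C(C)C)c1C[C@H]1OS(=O)O[C@H]1c1ccc(OC)c(OCc2ccccc2)c1
F6 | step 7 | cyclobutane-1,3-dione | O=C1CC(=O)C1
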